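All runs are calculated for substances that don't exist, and the scatter is random.

| flask | starting material | second substrate | precatalyst | remark | time |
|---|---|---|---|---|---|
| dawn | 27 mM | 1.1 equiv | 0.02 mol% | run made earlier |  |
| spring | 38 mM | 1.1 equiv | 0.02 mol% | run made earlier |  |
| autumn | 59 mM | 1.1 equiv | 0.02 mol% | run made earlier |  |
| noon | 27 mM | 1.1 equiv | 0.01 mol% | run made earlier |  |
| south | 27 mM | 1.10 equiv | 0.02 mol% | everything together at the start | 15 min |
| west | 27 mM | 1.10 equiv (fed, over 3.0 min) | 0.02 mol% | all else is in the flask from the start; the feed brings no volume worth counting | 15 min |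
| south-east | 27 mM (fed, over 3.0 min) | 1.10 equiv | 0.02 mol% | all else is in the flask from the start; the feed brings no volume worth counting | 15 min |

| run | time / min | target / % | starting material / % |
|---|---|---|---|
| dawn | 3.00 | 0.7 | 98.3 |
| dawn | 6.00 | 3.5 | 95.8 |
| dawn | 10.0 | 9.2 | 88.0 |
| dawn | 12.0 | 13.5 | 84.5 |
| dawn | 15.0 | 18.6 | 81.6 |
| spring | 3.00 | 1.4 | 97.6 |
| spring | 6.00 | 5.6 | 94.8 |
| spring | 10.0 | 13.7 | 87.6 |
| spring | 12.0 | 17.3 | 84.6 |
| spring | 15.0 | 22.3 | 76.0 |
| autumn | 1.33 | 0 | 99.6 |
| autumn | 4.00 | 3.7 | 98.9 |
| autumn | 8.00 | 10.5 | 88.7 |
| autumn | 10.0 | 16.2 | 83.6 |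
| autumn | 15.0 | 27.6 | 71.6 |
| noon | 3.00 | 0.6 | 97.0 |
| noon | 6.00 | 3.0 | 97.8 |
| noon | 10.0 | 4.9 | 96.0 |
| noon | 12.0 | 6.1 | 93.5 |
| noon | 15.0 | 7.3 | 90.8 |

(scatter of a reading: 1 percentage point)

- what was read earlier has a scatter of 1 percentage point, one standard deviation
- a reading or a percentage of target counts all its forms, free or not

- the best flask by amount of target, in percent of the starting material charged; "all alike" if 1.5 percentage points covers them all (south / west / south-east / all alike)
- amount of target at the end, in percent of the starting material charged, south
- amount of target at the end, in percent of the starting material charged, west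
- amount of target at the end, in percent of the starting material charged, south-east

- The dawn run, charged like south, reads 0.7% target at 3.00 min and 18.6% at 15.0 min; at 10.0 min it reads 9.2% against 8.27% from growth with the square of time, a gap within the scatter of 1 percentage point.
- Starting material is the limiting reagent, at 1 equiv against 1.10 equiv of second substrate; in south-east its balance is feed in minus turnover, with the feed ending at 3.0 min, while in west, where second substrate is fed over the same 3.0 min, starting material stands in the flask from the start and its balance has no feed term.
- The feed share φ = (feed time / run time)², the part of a run's target that square-law growth places inside the feed, is 4.00%.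
- My own reckoning prices that window at φ times 18.6%, or 0.74 points, below the margin of 1.5 points, so the three flasks should come out alike near 18.6%.
- One number suffices if the catalyst's build-up continues during the feed, and no earlier run delays a reagent to test this. Noon, at 0.01 mol% precatalyst, reads 7.3%, while autumn's 2.19-fold concentration gives a 1.48-fold percentage.
- The forecast gives south as best, with 19%, 16.5% and 16.5%: “A 3-minute linear feed delays availability by about 1.5 minutes on average”. Its feed cost of 2.5 points exceeds my window.
- The flasks give all alike: south 18.0%, west 17.7%, south-east 18.0%.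

    starting material + enzyme ⇌ starting complex (K = 890 M⁻¹, k = 12000 M⁻¹ s⁻¹)
    second substrate + starting complex ⇌ ternary complex (K = 17.0 M⁻¹, k = 2300 M⁻¹ s⁻¹)
    ternary complex → enzyme + target (k = 5.50 s⁻¹)
    crystals ⇌ target, rate k4*(cs4 - [target]) while solid is left; crystals form when [target] > cs4 (solubility = 1.10 mM, k = 0.00900 s⁻¹)
    precatalyst → enzyme (k = 0.00260 s⁻¹)

- The precatalyst half-life, 4.44 min, is longer than the feed, and precatalyst stands at 31.0% in south, 31.0% in west and 31.0% in south-east at 7.50 min. With φ on 18.0%, the window is 0.72 points, and west trails south by 0.30 points, less.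
- Charging 1.90 equiv of second substrate holds both times, so φ stays 4.00%; that neighbour of south computes to 25.7% target, which prices its window at 1 point, below the margin.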